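**Retrosynthetic overview**

1. Target 16 ⇐ desilylation and hydride opening of γ-lactone 14 ⇐ Baeyer–Villiger oxygen insertion (retention at C7) into cyclobutanone 13.
2. Feature used: on the oxolane ring (O1, C2–C5) the hydroxymethyl carbon C9 on C3 and the carbinol carbon C7 on C4 are cis and lack only a C9–C7 bond to make a four-membered ring fused across C3–C4. Cyclobutanone 13 is therefore cut into aryl ketene 12 (C9 to C3, C7 to C4) and (S)-2-aryl-2,5-dihydrofuran 11.
3. 11 ⇐ ring-closing metathesis of allyl ether 10 ⇐ (S)-aryl vinyl carbinol 8 (lipase resolution) ⇐ aldehyde 5 + vinylmagnesium bromide 6; 12 ⇐ acid chloride 3 ⇐ homovanillic acid 1.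
4. Ring order: oxolane (metathesis), then cyclobutanone ([2+2]), then γ-lactone (ring expansion), which is reopened so that only the oxolane remains.

Key step: step 8

Remark: atom labels follow the oxolane (O1, C2 bearing the catechol, C3, C4, C5), with C7 the benzylic carbinol carbon and C9 the hydroxymethyl carbon; all three phenols are carried as tert-butyldimethylsilyl (TBS) ethers, and the crude acid chloride 3 is treated as an isolated compound.

**Route**

Step 1
Reactants: 1 homovanillic acid
Product: 2 tert-butyldimethylsilyl [4-(tert-butyldimethylsilyloxy)-3-methoxyphenyl]acetate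
Conditions: TBSCl (2.3 equiv), imidazole (5 equiv), DMF, rt; pentane extraction, cold water wash
Reagents that add atoms: tert-butyldimethylsilyl chloride, C[Si](C)(Cl)C(C)(C)C
Why: Silylation with TBSCl/imidazole should cap both the phenol (silyl ether) and the acid (silyl ester), which protects the phenol and prepares the carboxyl group for neutral conversion into the acid chloride.

Step 2
Reactants: 2 tert-butyldimethylsilyl [4-(tert-butyldimethylsilyloxy)-3-methoxyphenyl]acetate
Product: 3 [4-(tert-butyldimethylsilyloxy)-3-methoxyphenyl]acetyl chloride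
Conditions: (COCl)2 (1.3 equiv), DMF (cat.), CH2Cl2, 0 °C → rt; volatiles removed, used crude
Reagents that add atoms: oxalyl chloride, O=C(Cl)C(=O)Cl
Why: A silyl ester reacts with the chloroiminium (Vilsmeier) species from oxalyl chloride/DMF to give the acid chloride with loss of TBSCl, CO and CO2 and without free HCl, so the aryl silyl ether should survive (acid chloride formation from a silyl ester under neutral conditions).

Step 3
Reactants: 4 3,4-dihydroxybenzaldehyde
Product: 5 3,4-bis(tert-butyldimethylsilyloxy)benzaldehyde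
Conditions: TBSCl (2.4 equiv), imidazole (5 equiv), DMF, rt
Reagents that add atoms: tert-butyldimethylsilyl chloride, C[Si](C)(Cl)C(C)(C)C
Why: Standard bis-silylation of a catechol, giving phenol protection that tolerates the Grignard, metathesis, ketene, peracid and hydride steps and is removed by fluoride at the end.

Step 4
Reactants: 5 3,4-bis(tert-butyldimethylsilyloxy)benzaldehyde; 6 vinylmagnesium bromide
Product: 7 rac-1-[3,4-bis(tert-butyldimethylsilyloxy)phenyl]prop-2-en-1-ol
Conditions: THF, −78 → 0 °C; H2O/aq NH4Cl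
Reagents that add atoms: none
Why: Grignard 1,2-addition to an aromatic aldehyde should give the racemic aryl vinyl carbinol, the aryl silyl ethers being stable to the magnesium alkoxide at low temperature.

Step 5
Reactants: 7 rac-1-[3,4-bis(tert-butyldimethylsilyloxy)phenyl]prop-2-en-1-ol
Product: 8 (S)-1-[3,4-bis(tert-butyldimethylsilyloxy)phenyl]prop-2-en-1-ol
Conditions: immobilised Candida antarctica lipase B, vinyl acetate (3 equiv), MTBE, 35 °C, stopped just past half conversion; chromatography
Reagents that add atoms: none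
Why: Lipase-catalysed kinetic resolution by transesterification: with aryl as the large and vinyl as the medium substituent the usual large/medium-substituent rule for lipases predicts acetylation of the (R)-alcohol, so the (S)-alcohol 8 should be left unreacted, and this sets the C2 stereocentre of the target.

Step 6
Reactants: 8 (S)-1-[3,4-bis(tert-butyldimethylsilyloxy)phenyl]prop-2-en-1-ol; 9 allyl bromide
Product: 10 (S)-4-[1-(allyloxy)prop-2-en-1-yl]-1,2-bis(tert-butyldimethylsilyloxy)benzene
Conditions: NaH (1.3 equiv), 9 (3 equiv), Bu4NI (cat.), THF, 0 °C → rt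
Reagents that add atoms: none
Why: Williamson etherification of the sodium alkoxide with the reactive allyl halide leaves the stereocentre untouched, and THF, low temperature and excess electrophile should keep silyl transfer from the aryl ethers to the alkoxide slow.

Step 7
Reactants: 10 (S)-4-[1-(allyloxy)prop-2-en-1-yl]-1,2-bis(tert-butyldimethylsilyloxy)benzene
Product: 11 (S)-2-[3,4-bis(tert-butyldimethylsilyloxy)phenyl]-2,5-dihydrofuran
Conditions: second-generation Grubbs catalyst (2 mol%), 1,4-benzoquinone (10 mol%), CH2Cl2 (0.02 M), 40 °C; filtration through Et3N-treated silica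
Reagents that add atoms: none
Why: Ring-closing metathesis of the diallyl ether should close the oxolane as its 2,5-dihydro form with loss of ethene, and benzoquinone suppresses ruthenium-hydride migration of the double bond to the enol ether isomer, which would otherwise capture the ketene in step 8.

Step 8
Reactants: 3 [4-(tert-butyldimethylsilyloxy)-3-methoxyphenyl]acetyl chloride; 11 (S)-2-[3,4-bis(tert-butyldimethylsilyloxy)phenyl]-2,5-dihydrofuran
Product: 13 endo-aryl cyclobutanone (1R,4S,5S,7R)-4-[3,4-bis(tert-butyldimethylsilyloxy)phenyl]-7-[4-(tert-butyldimethylsilyloxy)-3-methoxyphenyl]-3-oxabicyclo[3.2.0]heptan-6-one, via aryl ketene 12 (not isolated)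
Conditions: Et3N (4 equiv), toluene, 80 °C; 3 (3 equiv) added by syringe pump over 10 h to 11 (0.5 M); stopped at end of addition
Reagents that add atoms: none
Why: Et3N eliminates HCl from 3 to give aryl ketene 12, whose electrophilic carbonyl carbon is attacked by the C3=C4 π bond of 11 in a concerted but asynchronous [2+2] (suprafacial on the alkene, antarafacial on the ketene), the C3–C9 bond forming ahead of the C4–C7 bond. The closest known reaction type is the thermal cycloaddition of monosubstituted ketenes generated from acid chlorides with cyclopentene-type alkenes (phenylketene with cyclopentadiene), applied here to an unactivated cyclic alkene at the limit of that scope, which is why the ketene is kept at low stationary concentration by slow addition of excess 3 to concentrated 11. The cyclobutanone closes by intermolecular [2+2] cycloaddition across C3–C4, and because the alkene reacts suprafacially the ring fusion can only be cis, which fixes the 3,4-cis relation of the future CH2OH and ArCH(OH) arms. C3 and C4 are controlled by the C2 stereocentre, whose aryl group shields one face so that both bonds form anti to it (2,3-trans), and C7 is set under kinetic control by the ketene approaching with its hydrogen toward the alkene, which turns the aryl group onto the concave (endo) face on closure. The selectivity least secured by the substrate is the regiochemistry (carbonyl carbon to C3, ArCH to C4): it rests only on the later-forming, more encumbered bond closing at C4 beside the unsubstituted C5 methylene and on C4 tolerating the transient positive charge slightly better than C3, whose neighbour C2 carries both oxygen and aryl, so a regioisomer is to be expected as a by-product and removed by chromatography. Contact of 13 with the amine is kept short because the endo-aryl centre can epimerise to the exo isomer by enolisation.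

Step 9
Reactants: 13 endo-aryl cyclobutanone
Product: 14 (3R,3aR,6S,6aS)-6-[3,4-bis(tert-butyldimethylsilyloxy)phenyl]-3-[4-(tert-butyldimethylsilyloxy)-3-methoxyphenyl]tetrahydro-1H,3H-furo[3,4-c]furan-1-one
Conditions: mCPBA (1.5 equiv), CH2Cl2, 0 °C → rt; aq Na2S2O3/NaHCO3 wash
Reagents that add atoms: meta-chloroperoxybenzoic acid, OOC(=O)c1cccc(Cl)c1
Why: Baeyer–Villiger oxidation driven by release of cyclobutanone strain: in the Criegee adduct the electron-rich secondary benzylic carbon C7 should migrate in preference to C3 (a secondary alkyl carbon deactivated by the β-oxygen at C2), and migration proceeds with retention, so the endo-aryl centre becomes (7R).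

Step 10
Reactants: 14 bicyclic γ-lactone
Product: 15 (R)-[(3R,4R,5S)-5-[3,4-bis(tert-butyldimethylsilyloxy)phenyl]-4-(hydroxymethyl)oxolan-3-yl][4-(tert-butyldimethylsilyloxy)-3-methoxyphenyl]methanol
Conditions: LiAlH4 (2 equiv), THF, 0 °C; Na2SO4·10H2O quench
Reagents that add atoms: none
Why: Hydride reduction of the lactone to the 1,4-diol turns C9 into the CH2OH arm on C3 and frees the C7 hydroxyl without touching any stereocentre, aryl silyl ethers being tolerated at 0 °C.

Step 11
Reactants: 15 tris-silylated diol
Product: 16 4-[(2S,3R,4R)-4-[(R)-hydroxy(4-hydroxy-3-methoxyphenyl)methyl]-3-(hydroxymethyl)oxolan-2-yl]benzene-1,2-diol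
Conditions: Bu4NF (3.5 equiv), AcOH (3.5 equiv), THF, 0 °C, Ar; pH 7 buffer work-up
Reagents that add atoms: none
Why: Fluoride cleavage of the three aryl silyl ethers; the acetic acid buffer keeps the phenoxide concentration low, which should protect the 4-hydroxybenzylic alcohol from quinone methide formation and the catechol from autoxidation.

**Compound list**

1 | homovanillic acid | COc1cc(CC(=O)O)ccc1O | starting material
2 | tert-butyldimethylsilyl [4-(tert-butyldimethylsilyloxy)-3-methoxyphenyl]acetate | COc1cc(CC(=O)O[Si](C)(C)C(C)(C)C)ccc1O[Si](C)(C)C(C)(C)C | intermediate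
3 | [4-(tert-butyldimethylsilyloxy)-3-methoxyphenyl]acetyl chloride | COc1cc(CC(=O)Cl)ccc1O[Si](C)(C)C(C)(C)C | intermediate
4 | 3,4-dihydroxybenzaldehyde | O=Cc1ccc(O)c(O)c1 | starting material
5 | 3,4-bis(tert-butyldimethylsilyloxy)benzaldehyde | O=Cc1ccc(O[Si](C)(C)C(C)(C)C)c(O[Si](C)(C)C(C)(C)C)c1 | intermediate
6 | vinylmagnesium bromide | C=C[Mg]Br | starting material
7 | rac-1-[3,4-bis(tert-butyldimethylsilyloxy)phenyl]prop-2-en-1-ol | C=CC(O)c1ccc(O[Si](C)(C)C(C)(C)C)c(O[Si](C)(C)C(C)(C)C)c1 | intermediate
8 | (S)-1-[3,4-bis(tert-butyldimethylsilyloxy)phenyl]prop-2-en-1-ol | C=C[C@H](O)c1ccc(O[Si](C)(C)C(C)(C)C)c(O[Si](C)(C)C(C)(C)C)c1 | intermediate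
9 | allyl bromide | C=CCBr | starting material
10 | (S)-4-[1-(allyloxy)prop-2-en-1-yl]-1,2-bis(tert-butyldimethylsilyloxy)benzene | C=CCO[C@@H](C=C)c1ccc(O[Si](C)(C)C(C)(C)C)c(O[Si](C)(C)C(C)(C)C)c1 | intermediate
11 | (S)-2-[3,4-bis(tert-butyldimethylsilyloxy)phenyl]-2,5-dihydrofuran | C1=C[C@@H](c2ccc(O[Si](C)(C)C(C)(C)C)c(O[Si](C)(C)C(C)(C)C)c2)OC1 | intermediate
12 | [4-(tert-butyldimethylsilyloxy)-3-methoxyphenyl]ketene | O=C=Cc1ccc(O[Si](C)(C)C(C)(C)C)c(OC)c1 | intermediate (not isolated)
13 | (1R,4S,5S,7R)-4-[3,4-bis(tert-butyldimethylsilyloxy)phenyl]-7-[4-(tert-butyldimethylsilyloxy)-3-methoxyphenyl]-3-oxabicyclo[3.2.0]heptan-6-one (cis-fused, C7 aryl endo, C4 aryl anti to the four-membered ring) | O=C1[C@@H](c2ccc(O[Si](C)(C)C(C)(C)C)c(OC)c2)[C@H]2CO[C@H](c3ccc(O[Si](C)(C)C(C)(C)C)c(O[Si](C)(C)C(C)(C)C)c3)[C@@H]12 | intermediate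
14 | (3R,3aR,6S,6aS)-6-[3,4-bis(tert-butyldimethylsilyloxy)phenyl]-3-[4-(tert-butyldimethylsilyloxy)-3-methoxyphenyl]tetrahydro-1H,3H-furo[3,4-c]furan-1-one | O=C1O[C@@H](c2ccc(O[Si](C)(C)C(C)(C)C)c(OC)c2)[C@H]2CO[C@H](c3ccc(O[Si](C)(C)C(C)(C)C)c(O[Si](C)(C)C(C)(C)C)c3)[C@@H]12 | intermediate
15 | (R)-[(3R,4R,5S)-5-[3,4-bis(tert-butyldimethylsilyloxy)phenyl]-4-(hydroxymethyl)oxolan-3-yl][4-(tert-butyldimethylsilyloxy)-3-methoxyphenyl]methanol | COc1cc([C@H](O)[C@H]2CO[C@H](c3ccc(O[Si](C)(C)C(C)(C)C)c(O[Si](C)(C)C(C)(C)C)c3)[C@H]2CO)ccc1O[Si](C)(C)C(C)(C)C | intermediate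
16 | 4-[(2S,3R,4R)-4-[(R)-hydroxy(4-hydroxy-3-methoxyphenyl)methyl]-3-(hydroxymethyl)oxolan-2-yl]benzene-1,2-diol | COc1cc([C@H](O)[C@H]2CO[C@H](c3ccc(O)c(O)c3)[C@H]2CO)ccc1O | target

**Step count**

Total: 11 steps. Longest linear sequence: 9 steps (steps 3–11, from 3,4-dihydroxybenzaldehyde).

**Steps most likely to fail**

Step 8 (ketene [2+2]). What may go wrong: the aryl ketene dimerises or oligomerises faster than it adds to the unactivated C3=C4 bond, addition proceeds with incomplete regiocontrol, or the amine epimerises the endo-aryl centre to exo. The fallback sets out from 3 and 11 and comes back at 13. Acid chloride 3 is treated with dimethylamine to give N,N-dimethyl-2-[4-(tert-butyldimethylsilyloxy)-3-methoxyphenyl]acetamide F1. Tf2O and 2,4,6-collidine in 1,2-dichloroethane convert it into the keteniminium triflate F2, a cationic ketene equivalent that does not dimerise and is known to add to simple cycloalkenes. Its [2+2] cycloaddition with 11 should give the cyclobutaniminium triflate F3, and aqueous NaHCO3 hydrolysis the ketone, expected after iminium–enamine equilibration mainly as the more stable exo-aryl cyclobutanone F4. Deprotonation at the benzylic carbon with LiN(SiMe3)2 (THF, −78 °C) gives the lithium enolate F5, and protonation at −78 °C with 2,6-di-tert-butyl-4-methylphenol from the open convex face should place hydrogen exo and the aryl group endo, returning 13. The same enolate protonation can correct exo material formed in step 8 itself; regioisomers would still be separated by chromatography.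

Step 6 (O-allylation). What may go wrong: silyl groups transfer from the aryl oxygens to the sodium alkoxide, and the freed phenoxide is then allylated. The fallback sets out from 8 and comes back at 11, using only amine bases. Acryloyl chloride/Et3N (CH2Cl2, 0 °C) gives (S)-1-[3,4-bis(tert-butyldimethylsilyloxy)phenyl]allyl acrylate F6. Ring-closing metathesis (second-generation Grubbs catalyst, toluene, 80 °C) gives (S)-5-[3,4-bis(tert-butyldimethylsilyloxy)phenyl]furan-2(5H)-one F7. iBu2AlH (CH2Cl2, −78 → 0 °C) reduces the butenolide to (S,Z)-1-[3,4-bis(tert-butyldimethylsilyloxy)phenyl]but-2-ene-1,4-diol F8. TsCl/Et3N/DMAP (cat.) at −20 °C sulfonylates the primary hydroxyl to the primary monotosylate F9 (not isolated), which the secondary hydroxyl displaces in a 5-exo-tet closure with retention at the carbinol carbon, giving 11.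

Step 5 (lipase resolution). What may go wrong: acylation of the hindered aryl vinyl carbinol is slow or weakly enantioselective, leaving 8 in insufficient enantiomeric purity, and at best half of the material is usable. The fallback sets out from 5 and comes back at 11 by asymmetric catalysis. Dakin-type Baeyer–Villiger oxidation of the electron-rich aldehyde (mCPBA, CH2Cl2) gives 3,4-bis(tert-butyldimethylsilyloxy)phenyl formate F10. Et3N/MeOH cleaves it to 3,4-bis(tert-butyldimethylsilyloxy)phenol F11, and Tf2O/pyridine gives 3,4-bis(tert-butyldimethylsilyloxy)phenyl trifluoromethanesulfonate F12. Asymmetric Heck arylation of 2,3-dihydrofuran with F12 (Pd2(dba)3, (R)-4-tert-butyl-2-[2-(diphenylphosphino)phenyl]-4,5-dihydrooxazole, iPr2NEt, THF, 70 °C) should give 11 directly, this P,N-ligand class being known to leave the double bond in the 2,5-position. The ligand enantiomer is chosen by analogy with phenyl triflate and would be confirmed by comparison with 11 made from 8.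

**Further compounds**

F1 | step 8 | N,N-dimethyl-2-[4-(tert-butyldimethylsilyloxy)-3-methoxyphenyl]acetamide | COc1cc(CC(=O)N(C)C)ccc1O[Si](C)(C)C(C)(C)C
F2 | step 8 | N-[2-[4-(tert-butyldimethylsilyloxy)-3-methoxyphenyl]ethenylidene]-N-methylmethanaminium trifluoromethanesulfonate (keteniminium triflate) | COc1cc(C=C=[N+](C)C)ccc1O[Si](C)(C)C(C)(C)C.[O-]S(=O)(=O)C(F)(F)F
F3 | step 8 | cyclobutaniminium triflate of 13 (C7 configuration not fixed) | C[N+](C)=C1C(c2ccc(O[Si](C)(C)C(C)(C)C)c(OC)c2)[C@H]2CO[C@H](c3ccc(O[Si](C)(C)C(C)(C)C)c(O[Si](C)(C)C(C)(C)C)c3)[C@@H]12.[O-]S(=O)(=O)C(F)(F)F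
F4 | step 8 | (1R,4S,5S,7S)-4-[3,4-bis(tert-butyldimethylsilyloxy)phenyl]-7-[4-(tert-butyldimethylsilyloxy)-3-methoxyphenyl]-3-oxabicyclo[3.2.0]heptan-6-one (exo-aryl epimer) | O=C1[C@H](c2ccc(O[Si](C)(C)C(C)(C)C)c(OC)c2)[C@H]2CO[C@H](c3ccc(O[Si](C)(C)C(C)(C)C)c(O[Si](C)(C)C(C)(C)C)c3)[C@@H]12
F5 | step 8 | lithium enolate of 13 (C6–C7 enolate) | [Li+].[O-]C1=C(c2ccc(O[Si](C)(C)C(C)(C)C)c(OC)c2)[C@H]2CO[C@H](c3ccc(O[Si](C)(C)C(C)(C)C)c(O[Si](C)(C)C(C)(C)C)c3)[C@@H]12
F6 | step 6 | (S)-1-[3,4-bis(tert-butyldimethylsilyloxy)phenyl]allyl acrylate | C=CC(=O)O[C@@H](C=C)c1ccc(O[Si](C)(C)C(C)(C)C)c(O[Si](C)(C)C(C)(C)C)c1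
F7 | step 6 | (S)-5-[3,4-bis(tert-butyldimethylsilyloxy)phenyl]furan-2(5H)-one | O=C1C=C[C@@H](c2ccc(O[Si](C)(C)C(C)(C)C)c(O[Si](C)(C)C(C)(C)C)c2)O1
F8 | step 6 | (S,Z)-1-[3,4-bis(tert-butyldimethylsilyloxy)phenyl]but-2-ene-1,4-diol | OC/C=C\[C@H](O)c1ccc(O[Si](C)(C)C(C)(C)C)c(O[Si](C)(C)C(C)(C)C)c1
F9 | step 6 | (S,Z)-4-[3,4-bis(tert-butyldimethylsilyloxy)phenyl]-4-hydroxybut-2-en-1-yl 4-methylbenzenesulfonate | Cc1ccc(cc1)S(=O)(=O)OC/C=C\[C@H](O)c1ccc(O[Si](C)(C)C(C)(C)C)c(O[Si](C)(C)C(C)(C)C)c1
F10 | step 5 | 3,4-bis(tert-butyldimethylsilyloxy)phenyl formate | O=COc1ccc(O[Si](C)(C)C(C)(C)C)c(O[Si](C)(C)C(C)(C)C)c1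
F11 | step 5 | 3,4-bis(tert-butyldimethylsilyloxy)phenol | Oc1ccc(O[Si](C)(C)C(C)(C)C)c(O[Si](C)(C)C(C)(C)C)c1
F12 | step 5 | 3,4-bis(tert-butyldimethylsilyloxy)phenyl trifluoromethanesulfonate | O=S(=O)(Oc1ccc(O[Si](C)(C)C(C)(C)C)c(O[Si](C)(C)C(C)(C)C)c1)C(F)(F)F
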